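**Retrosynthetic overview**
1. Rigidin C ⇒ its O,O'-dibenzyl ether. Both phenols are released in a final hydrogenolysis.
2. The pyrimidinedione ring is formed last. It comes from a 2-amino-5-aroyl-4-arylpyrrole-3-carboxamide plus one carbonyl carbon from oxalyl chloride (N1–C2 and C2–N3 bonds).
3. The pyrrole ring is formed first. The key C5–C6 bond comes from an intermolecular Michael addition of the α-carbon of an N-mesyl α-aminoketone to a benzylidene cyanoacetamide. Closure of N onto C≡N and loss of MeSO2⁻ then aromatise the ring.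
4. The acceptor comes from O-benzylvanillin and cyanoacetamide (Knoevenagel). The donor comes from 4-hydroxyacetophenone by benzylation, α-bromination, Delépine amination and mesylation.

**Assumption:** Rigidin C has no stereocentre and is achiral, so the given SMILES defines it fully. The only stereo-element in the route is the transient E alkene of 10.

**Step 1**
Reactants: 1 4-hydroxyacetophenone
Product: 2 4-(benzyloxy)acetophenone
Conditions: BnBr (1.1 equiv), K2CO3 (1.5 equiv), acetone, reflux
Reagents that add atoms: benzyl bromide, BrCc1ccccc1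
Why: This is a Williamson ether synthesis in which the acidic phenol is the only site K2CO3 deprotonates and the phenoxide displaces a benzylic bromide cleanly.

**Step 2**
Reactants: 2 4-(benzyloxy)acetophenone
Product: 3 2-bromo-1-[4-(benzyloxy)phenyl]ethan-1-one
Conditions: CuBr2 (2.1 equiv), EtOAc/CHCl3 1:1, reflux
Reagents that add atoms: copper dibromide CuBr2, [Cu+2].[Br-].[Br-]
Why: Heterogeneous α-bromination of the enol with CuBr2 (King–Ostrum conditions) stops at the monobromide and leaves the acyl-deactivated ring and the benzyl ether untouched.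

**Step 3**
Reactants: 3 2-bromo-1-[4-(benzyloxy)phenyl]ethan-1-one
Product: 4 1-{2-[4-(benzyloxy)phenyl]-2-oxoethyl}-1,3,5,7-tetraazaadamantan-1-ium bromide
Conditions: (CH2)6N4 (1.05 equiv), CHCl3, rt; filter the salt
Reagents that add atoms: hexamethylenetetramine, C1N2CN3CN1CN(C2)C3
Why: This SN2 quaternisation is the first stage of the Delépine reaction, and the salt precipitates so only one alkylation at nitrogen can occur.

**Step 4**
Reactants: 4 hexaminium bromide
Product: 5 2-amino-1-[4-(benzyloxy)phenyl]ethan-1-one hydrochloride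
Conditions: conc. HCl, EtOH, rt → 40 °C; crystallise
Reagents that add atoms: hydrogen chloride, Cl
Why: Acid ethanolysis of the aminal cage (second stage of the Delépine reaction) leaves only the primary amine, which stays protonated so it cannot self-condense to a dihydropyrazine, and the aryl benzyl ether tolerates ethanolic HCl at this temperature.

**Step 5**
Reactants: 5 2-amino-1-[4-(benzyloxy)phenyl]ethan-1-one hydrochloride
Product: 6 N-{2-[4-(benzyloxy)phenyl]-2-oxoethyl}methanesulfonamide
Conditions: MsCl (1.1 equiv), Et3N (2.2 equiv, added last, slowly), CH2Cl2, 0 °C → rt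
Reagents that add atoms: methanesulfonyl chloride, CS(=O)(=O)Cl
Why: In this N-sulfonylation the amine is liberated in the presence of MsCl and trapped faster than it dimerises, and the mesyl group later serves as the leaving group that aromatises the pyrrole.

**Step 6**
Reactants: 7 vanillin
Product: 8 4-(benzyloxy)-3-methoxybenzaldehyde
Conditions: BnBr (1.1 equiv), K2CO3 (1.5 equiv), DMF, rt
Reagents that add atoms: benzyl bromide, BrCc1ccccc1
Why: This is a Williamson ether synthesis at the only acidic site, and the aldehyde and methyl ether are inert to K2CO3.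

**Step 7**
Reactants: 8 4-(benzyloxy)-3-methoxybenzaldehyde; 9 2-cyanoacetamide
Product: 10 (E)-3-[4-(benzyloxy)-3-methoxyphenyl]-2-cyanoprop-2-enamide
Conditions: piperidine (10 mol %), EtOH, reflux; product crystallises
Reagents that add atoms: none
Why: In this Knoevenagel condensation, reversible addition and dehydration give the thermodynamic E alkene (aryl cis to the small cyano group), whose geometry is lost in the next step anyway.

**Step 8 (key step)**
Reactants: 6 N-{2-[4-(benzyloxy)phenyl]-2-oxoethyl}methanesulfonamide; 10 (E)-3-[4-(benzyloxy)-3-methoxyphenyl]-2-cyanoprop-2-enamide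
Product: 14 2-amino-5-[4-(benzyloxy)benzoyl]-4-[4-(benzyloxy)-3-methoxyphenyl]-1H-pyrrole-3-carboxamide, via Michael adduct 11 (not isolated), via N-mesyl-2-aminopyrroline 12 (not isolated), via 3H-pyrrole tautomer 13 (not isolated)
Conditions: 10 (1.2 equiv), K2CO3 (1.0 equiv), EtOH, reflux, 14 h; pour into water, filter, recrystallise
Reagents that add atoms: none
Why: The ketone-stabilised carbanion of 6 adds to the doubly activated alkene of 10 in an intermolecular Michael addition (the new C–C bond), after which 5-exo-dig closure of the sulfonamide nitrogen on the nitrile, E1cB loss of methanesulfinate and tautomerisation drive everything irreversibly to the aromatic pyrrole, erasing the three transient stereocentres so that no stereocontrol is needed.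

**Step 9**
Reactants: 14 2-amino-5-[4-(benzyloxy)benzoyl]-4-[4-(benzyloxy)-3-methoxyphenyl]-1H-pyrrole-3-carboxamide
Product: 16 6-[4-(benzyloxy)benzoyl]-5-[4-(benzyloxy)-3-methoxyphenyl]-1H-pyrrolo[2,3-d]pyrimidine-2,4(3H,7H)-dione, via acyl isocyanate 15 (not isolated)
Conditions: (COCl)2 (4 equiv), diglyme, rt → 160 °C, N2
Reagents that add atoms: oxalyl chloride, O=C(Cl)C(=O)Cl
Why: In a Speziale-type reaction oxalyl chloride converts the primary carboxamide into an acyl isocyanate with loss of CO, and the adjacent 2-amino group adds to it intramolecularly to close the six-membered cyclic acylurea, while ketone, benzyl ethers and methyl ether are unaffected.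

**Step 10**
Reactants: 16 O,O'-dibenzylrigidin C
Product: 17 Rigidin C
Conditions: H2 (1 atm), 10% Pd/C, DMF/MeOH 1:1, rt
Reagents that add atoms: none
Why: Catalytic hydrogenolysis cleaves both aryl benzyl ethers under neutral conditions, the methyl ether is inert, and the diaryl ketone is a strongly deactivated vinylogous amide that is not reduced at 1 atm without acid.

**Compound list**
1 | 4-hydroxyacetophenone | CC(=O)c1ccc(O)cc1 | starting material
2 | 4-(benzyloxy)acetophenone | CC(=O)c1ccc(OCc2ccccc2)cc1 | intermediate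
3 | 2-bromo-1-[4-(benzyloxy)phenyl]ethan-1-one | O=C(CBr)c1ccc(OCc2ccccc2)cc1 | intermediate
4 | 1-{2-[4-(benzyloxy)phenyl]-2-oxoethyl}-1,3,5,7-tetraazaadamantan-1-ium bromide | [Br-].O=C(C[N+]12CN3CN(C1)CN(C3)C2)c1ccc(OCc2ccccc2)cc1 | intermediate
5 | 2-amino-1-[4-(benzyloxy)phenyl]ethan-1-one hydrochloride | [Cl-].[NH3+]CC(=O)c1ccc(OCc2ccccc2)cc1 | intermediate
6 | N-{2-[4-(benzyloxy)phenyl]-2-oxoethyl}methanesulfonamide | CS(=O)(=O)NCC(=O)c1ccc(OCc2ccccc2)cc1 | intermediate
7 | vanillin (4-hydroxy-3-methoxybenzaldehyde) | COc1cc(C=O)ccc1O | starting material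
8 | 4-(benzyloxy)-3-methoxybenzaldehyde | COc1cc(C=O)ccc1OCc1ccccc1 | intermediate
9 | 2-cyanoacetamide | N#CCC(N)=O | starting material
10 | (E)-3-[4-(benzyloxy)-3-methoxyphenyl]-2-cyanoprop-2-enamide | NC(=O)/C(C#N)=C/c1ccc(OCc2ccccc2)c(OC)c1 | intermediate
11 | Michael adduct, 5-[4-(benzyloxy)phenyl]-3-[4-(benzyloxy)-3-methoxyphenyl]-2-cyano-4-(methanesulfonamido)-5-oxopentanamide, diastereomer mixture, not isolated | CS(=O)(=O)NC(C(=O)c1ccc(OCc2ccccc2)cc1)C(c1ccc(OCc2ccccc2)c(OC)c1)C(C#N)C(N)=O | intermediate
12 | 2-amino-5-[4-(benzyloxy)benzoyl]-4-[4-(benzyloxy)-3-methoxyphenyl]-1-(methylsulfonyl)-4,5-dihydro-1H-pyrrole-3-carboxamide, diastereomer mixture, not isolated | CS(=O)(=O)N1C(N)=C(C(N)=O)C(c2ccc(OCc3ccccc3)c(OC)c2)C1C(=O)c1ccc(OCc2ccccc2)cc1 | intermediate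
13 | 5-amino-2-[4-(benzyloxy)benzoyl]-3-[4-(benzyloxy)-3-methoxyphenyl]-3H-pyrrole-4-carboxamide, racemic, not isolated | NC1=C(C(N)=O)C(c2ccc(OCc3ccccc3)c(OC)c2)C(C(=O)c2ccc(OCc3ccccc3)cc2)=N1 | intermediate
14 | 2-amino-5-[4-(benzyloxy)benzoyl]-4-[4-(benzyloxy)-3-methoxyphenyl]-1H-pyrrole-3-carboxamide | NC(=O)c1c(N)[nH]c(C(=O)c2ccc(OCc3ccccc3)cc2)c1-c1ccc(OCc2ccccc2)c(OC)c1 | intermediate
15 | 2-amino-5-[4-(benzyloxy)benzoyl]-4-[4-(benzyloxy)-3-methoxyphenyl]-1H-pyrrole-3-carbonyl isocyanate, not isolated | Nc1[nH]c(C(=O)c2ccc(OCc3ccccc3)cc2)c(-c2ccc(OCc3ccccc3)c(OC)c2)c1C(=O)N=C=O | intermediate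
16 | 6-[4-(benzyloxy)benzoyl]-5-[4-(benzyloxy)-3-methoxyphenyl]-1H-pyrrolo[2,3-d]pyrimidine-2,4(3H,7H)-dione | COc1cc(-c2c(C(=O)c3ccc(OCc4ccccc4)cc3)[nH]c3[nH]c(=O)[nH]c(=O)c23)ccc1OCc1ccccc1 | intermediate
17 | Rigidin C, 6-(4-hydroxybenzoyl)-5-(4-hydroxy-3-methoxyphenyl)-1H-pyrrolo[2,3-d]pyrimidine-2,4(3H,7H)-dione | COc1cc(-c2c(C(=O)c3ccc(O)cc3)[nH]c3[nH]c(=O)[nH]c(=O)c23)ccc1O | target

**Total step count:** 10
**Longest linear sequence:** 8 steps (1 → 2 → 3 → 4 → 5 → 6 → 14 → 16 → 17). The vanillin branch (7 → 8 → 10) joins at step 8.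

**Three steps most likely to fail**

Step 8. The two alkoxy donors make the alkene of 10 a sluggish acceptor. Reversible aza-Michael addition or retro-Knoevenagel cleavage could therefore outrun the productive C-addition. The fallback changes the acceptor fragment and installs the carboxamide afterwards.
- It sets out from aldehyde 8, which is condensed with malononitrile (cat. piperidine, EtOH, rt) to give 2-[4-(benzyloxy)-3-methoxybenzylidene]propanedinitrile F1. This is a far stronger Michael acceptor.
- F1 is combined with sulfonamide 6 (K2CO3, EtOH, reflux). The same Michael addition, ring closure and sulfinate loss give 2-amino-5-[4-(benzyloxy)benzoyl]-4-[4-(benzyloxy)-3-methoxyphenyl]-1H-pyrrole-3-carbonitrile F2.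
- The nitrile of F2 is hydrated with 30% H2O2, K2CO3 and DMSO at rt (Radziszewski-type hydration). This returns to the route at 14.

Step 9. Hot oxalyl chloride and HCl may acylate the amine or pyrrole nitrogen to give oxamides, or may erode the benzyl ethers. The fallback reverses the roles of the two nitrogens and works under basic conditions.
- It sets out from 14, whose 2-amino group is acylated with phenyl chloroformate (pyridine, THF, 0 °C → 50 °C). The product is phenyl N-{5-[4-(benzyloxy)benzoyl]-4-[4-(benzyloxy)-3-methoxyphenyl]-3-carbamoyl-1H-pyrrol-2-yl}carbamate F3.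
- DBU in hot dioxane then makes the carboxamide nitrogen attack the carbamate and expel phenoxide. This closes the pyrimidinedione and returns to the route at 16.

Step 5. The free base of 5 self-condenses to dihydropyrazines, bis-mesylation is possible, and the quality of 5 depends on the Delépine hydrolysis. The fallback never generates a free α-aminoketone.
- It sets out from bromoketone 3, which N-alkylates commercial tert-butyl (methylsulfonyl)carbamate (K2CO3, DMF, rt). Only one acidic N–H is present, so over-alkylation is impossible.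
- The product is tert-butyl N-{2-[4-(benzyloxy)phenyl]-2-oxoethyl}-N-(methylsulfonyl)carbamate F4.
- Removal of the Boc group with TFA/CH2Cl2 (0 °C → rt) returns to the route at 6.

**Further compounds**
F1 | step 8 | 2-[4-(benzyloxy)-3-methoxybenzylidene]propanedinitrile | N#CC(C#N)=Cc1ccc(OCc2ccccc2)c(OC)c1
F2 | step 8 | 2-amino-5-[4-(benzyloxy)benzoyl]-4-[4-(benzyloxy)-3-methoxyphenyl]-1H-pyrrole-3-carbonitrile | N#Cc1c(N)[nH]c(C(=O)c2ccc(OCc3ccccc3)cc2)c1-c1ccc(OCc2ccccc2)c(OC)c1
F3 | step 9 | phenyl N-{5-[4-(benzyloxy)benzoyl]-4-[4-(benzyloxy)-3-methoxyphenyl]-3-carbamoyl-1H-pyrrol-2-yl}carbamate | NC(=O)c1c(NC(=O)Oc2ccccc2)[nH]c(C(=O)c2ccc(OCc3ccccc3)cc2)c1-c1ccc(OCc2ccccc2)c(OC)c1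
F4 | step 5 | tert-butyl N-{2-[4-(benzyloxy)phenyl]-2-oxoethyl}-N-(methylsulfonyl)carbamate | CC(C)(C)OC(=O)N(CC(=O)c1ccc(OCc2ccccc2)cc1)S(C)(=O)=O
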